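**Retrosynthetic overview** (labdane numbering; the target is an ent-labdane)
1. The target comes from its C6 epimer by an aldehyde-assisted allylic inversion, and that epimer from an 18-hydroxy-7-en-6-one by Luche reduction.
2. Ring B (C5–C6–C7–C8–C9–C10) is closed last, through the C9–C10 bond, by cation–olefin cyclisation of a monocyclic ring-A dienynol. This sets C10 and C9 and, after hydrolysis, gives the C6 oxygen, the 7,8-alkene and H5.
3. Enabling feature: O18 on C4 of ring A is 1,4 to C6. It adds to the C6≡C7 alkyne and forms a temporary oxolane (O18–C18–C4–C5–C6). This holds the C6–C5–C10 oxocarbenium/allyl cation flat with the C4 methyl axial over one face of C10; water opens the ring again.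
4. The dienynol comes from Sonogashira coupling of a ring-A enol triflate (C4 set by auxiliary-controlled methylation of methyl 2-oxocyclohexane-1-carboxylate) with an (E)-enyne made from methyl geranate.
5. Ring order: ring A (purchased) → temporary oxolane → ring B.

Key step: step 9

Assumption: the lithio-enamine of the D-valine tert-butyl ester auxiliary is taken to be methylated to the (S) quaternary centre under the toluene/HMPA protocol; if the sense is the opposite, the L-configured auxiliary is used and nothing else changes.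

**Step 1**
Reactants: 1 methyl 2-oxocyclohexane-1-carboxylate; 2 tert-butyl D-valinate
Product: 3 methyl 2-{[(2R)-1-tert-butoxy-3-methyl-1-oxobutan-2-yl]amino}cyclohex-1-ene-1-carboxylate
Conditions: BF3·OEt2 (cat.), benzene, reflux, azeotropic removal of water
Reagents that add atoms: none
Why: Acid-catalysed condensation of a β-keto ester with a primary amine gives the chelated (Z)-enamino ester (enamine formation); the only stereocentre is that of the auxiliary.

**Step 2**
Reactants: 3 methyl 2-{[(2R)-1-tert-butoxy-3-methyl-1-oxobutan-2-yl]amino}cyclohex-1-ene-1-carboxylate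
Product: 5 methyl (1S)-1-methyl-2-oxocyclohexane-1-carboxylate, via methylated imine 4 (not isolated)
Conditions: LDA, toluene, HMPA (1 equiv), −78 °C; MeI, −78 → −20 °C; then 10% aq. citric acid, rt
Reagents that add atoms: iodomethane, CI; water, O
Why: Auxiliary-controlled α-alkylation of a β-keto ester through its chelated lithio-enamine: the valine isopropyl group and the lithium-bound tert-butyl ester differentiate the two faces of the aza-enolate, so methyl iodide sets the (S) quaternary carbon in imine 4, which aqueous acid hydrolyses to the ketone with release of the auxiliary.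

**Step 3**
Reactants: 5 methyl (1S)-1-methyl-2-oxocyclohexane-1-carboxylate
Product: 6 methyl (1S,3RS)-1,3-dimethyl-2-oxocyclohexane-1-carboxylate
Conditions: LDA, THF, −78 °C; MeI, −78 → 0 °C
Reagents that add atoms: iodomethane, CI
Why: Kinetic deprotonation can only occur at C3 (the other α-carbon is quaternary), so the enolate methylation is regiospecific, and the configuration of the new methine is irrelevant because it becomes sp2 in step 4.

**Step 4**
Reactants: 6 methyl (1S,3RS)-1,3-dimethyl-2-oxocyclohexane-1-carboxylate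
Product: 7 methyl (1S)-1,3-dimethyl-2-{[(trifluoromethyl)sulfonyl]oxy}cyclohex-2-ene-1-carboxylate
Conditions: KHMDS, THF, −78 °C; PhNTf2, −78 → 0 °C
Reagents that add atoms: N-phenylbis(trifluoromethanesulfonimide), O=S(=O)(N(c1ccccc1)S(=O)(=O)C(F)(F)F)C(F)(F)F
Why: O-Sulfonylation of the only possible (tetrasubstituted) potassium enolate gives the enol triflate (enol triflate formation) without touching the quaternary stereocentre.

**Step 5**
Reactants: 7 methyl (1S)-1,3-dimethyl-2-{[(trifluoromethyl)sulfonyl]oxy}cyclohex-2-ene-1-carboxylate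
Product: 8 (6R)-6-(hydroxymethyl)-2,6-dimethylcyclohex-1-en-1-yl trifluoromethanesulfonate
Conditions: DIBAL-H (2.5 equiv), CH2Cl2, −78 → −20 °C; aq. potassium sodium tartrate
Reagents that add atoms: none
Why: DIBAL-H reduces the methyl ester to the primary alcohol at low temperature, conditions under which an enol triflate is inert (ester reduction).

**Step 6**
Reactants: 9 methyl geranate [methyl (2E)-3,7-dimethylocta-2,6-dienoate]
Product: 10 methyl (2E,6E)-3,7-dimethyl-8-oxoocta-2,6-dienoate
Conditions: SeO2 (1.1 equiv), 1,4-dioxane/H2O (95:5), reflux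
Reagents that add atoms: selenium dioxide, O=[Se]=O
Why: Selenium dioxide allylic oxidation (ene reaction, then [2,3]-shift) attacks the E-methyl group of the electron-rich trisubstituted alkene and leaves the deactivated enoate untouched, giving the (E)-enal.

**Step 7**
Reactants: 10 methyl (2E,6E)-3,7-dimethyl-8-oxoocta-2,6-dienoate
Product: 11 methyl (2E,6E)-3,7-dimethylnona-2,6-dien-8-ynoate
Conditions: dimethyl (1-diazo-2-oxopropyl)phosphonate, K2CO3, MeOH, 0 °C → rt
Reagents that add atoms: dimethyl (1-diazo-2-oxopropyl)phosphonate, COP(=O)(OC)C(=[N+]=[N-])C(C)=O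
Why: Seyferth–Gilbert homologation with the Ohira–Bestmann reagent converts the aldehyde into the terminal alkyne under mild carbonate conditions with retention of both alkene geometries.

**Step 8**
Reactants: 8 (6R)-6-(hydroxymethyl)-2,6-dimethylcyclohex-1-en-1-yl trifluoromethanesulfonate; 11 methyl (2E,6E)-3,7-dimethylnona-2,6-dien-8-ynoate
Product: 12 methyl (2E,6E)-9-[(6S)-6-(hydroxymethyl)-2,6-dimethylcyclohex-1-en-1-yl]-3,7-dimethylnona-2,6-dien-8-ynoate
Conditions: Pd(PPh3)4 (5 mol%), CuI (10 mol%), Et3N, DMF, rt → 45 °C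
Reagents that add atoms: none
Why: Sonogashira coupling of an enol triflate with a terminal alkyne forms the C5–C6 bond (labdane numbering) with retention at both partners; the free hydroxyl and the enoate are tolerated.

**Step 9**
Reactants: 12 methyl (2E,6E)-9-[(6S)-6-(hydroxymethyl)-2,6-dimethylcyclohex-1-en-1-yl]-3,7-dimethylnona-2,6-dien-8-ynoate
Product: 15 methyl (4S,5S,9R,10S,13E)-18-hydroxy-6-oxolabda-7,13-dien-15-oate, via Z-enol ether 13 (not isolated), via tricyclic dienol ether 14 (not isolated)
Conditions: Ph3PAuNTf2 (2 mol%), CH2Cl2, 0 °C; then Tf2NH (10 mol%), −40 → 0 °C; then THF/0.1 M aq. HCl, 0 °C → rt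
Reagents that add atoms: water, O
Why: Au(I) activates the C6≡C7 alkyne for anti 5-exo-dig attack of the C18 hydroxyl (protodeauration gives Z-enol ether 13); Tf2NH then protonates C7 to a planar 2-alkylidene-oxolanylium ion (C6=O⁺ ↔ C10⁺), C9 of the E-C8=C9 alkene adds to C10, loss of H7 gives dienol ether 14, and aqueous acid hydrolyses it with protonation at C5 to enone 15. The closest known reactions are the tandem alkynol cycloisomerisation/Prins cyclisation and the acid-promoted enone–olefin (cation–olefin) closure of ring B in monocyclic terpenoid ketones. Two rings close: the temporary oxolane O18–C18–C4–C5–C6 (5-exo-dig, opened again on hydrolysis) and ring B through the C9–C10 bond (6-endo-trig at the nucleophilic alkene, i.e. conjugate addition to the unsaturated oxocarbenium ion). C10 is controlled by the tether, which holds C18 in the plane of the cation so that the C4 methyl is pseudo-axial and C9 must add to the opposite face (C10 methyl cis to the C4 methyl, trans to C18); C9 follows from the E-alkene in a chair-like transition state with the side chain pseudo-equatorial; C5 follows from protonation of 14 anti to the two axial methyl groups, which is also the thermodynamic trans ring fusion. The step needs 5-exo rather than 6-endo O-attack (secured by ring size and by C6 being the alkyne carbon next to the tetrasubstituted C5=C10 bond), C7- rather than C9-protonation of 13 (kinetic α-protonation at low temperature, which avoids a Nazarov-type pentadienyl cation), and bonding at C10 rather than C6 (only C10 gives a six-membered ring).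

**Step 10**
Reactants: 15 methyl (4S,5S,9R,10S,13E)-18-hydroxy-6-oxolabda-7,13-dien-15-oate
Product: 16 methyl (4S,5S,6S,9R,10S,13E)-6,18-dihydroxylabda-7,13-dien-15-oate (C6 epimer of the target)
Conditions: NaBH4, CeCl3·7H2O, MeOH, −40 °C
Reagents that add atoms: none
Why: Luche 1,2-reduction of the enone: hydride can only reach C6 from the face opposite the two axial methyl groups on C4 and C10, which gives the axial (6S) allylic alcohol, the C6 epimer of the target.

**Step 11**
Reactants: 16 methyl (4S,5S,6S,9R,10S,13E)-6,18-dihydroxylabda-7,13-dien-15-oate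
Product: 17 methyl (4S,5S,6S,9R,10S,13E)-6-hydroxy-18-oxolabda-7,13-dien-15-oate
Conditions: TEMPO (10 mol%), PhI(OAc)2 (1.1 equiv), CH2Cl2, rt
Reagents that add atoms: none
Why: Oxoammonium (TEMPO) oxidation with PhI(OAc)2 as terminal oxidant is selective for a primary alcohol over the secondary allylic alcohol, which here is axial and flanked by two syn-axial methyl groups, and it stops at the aldehyde.

**Step 12**
Reactants: 17 methyl (4S,5S,6S,9R,10S,13E)-6-hydroxy-18-oxolabda-7,13-dien-15-oate
Product: 19 methyl (4S,5S,6R,9R,10S,13E)-6,18-dihydroxylabda-7,13-dien-15-oate, via lactol 18 (not isolated)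
Conditions: THF/H2O (4:1), HCl (0.1 M), 0 °C → rt; then NaHCO3 to pH 7–8, NaBH4, MeOH, 0 °C; non-acidic work-up
Reagents that add atoms: water, O
Why: Acid ionises the axial allylic C6–O bond and the C18 aldehyde (hydrate) oxygen, held on the opposite face by the equatorial C4–C18 bond, captures C6 in a five-membered ring (SN1 substitution with neighbouring-group participation, analogous to acid-induced allylic lactonisation), so lactol 18 forms with inversion at C6, and sodium borohydride then reduces it through its open hydroxy-aldehyde form without touching the enoate.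

**Compound list**
1 | methyl 2-oxocyclohexane-1-carboxylate | COC(=O)C1CCCCC1=O | starting material
2 | tert-butyl D-valinate | CC(C)[C@@H](N)C(=O)OC(C)(C)C | starting material
3 | methyl 2-{[(2R)-1-tert-butoxy-3-methyl-1-oxobutan-2-yl]amino}cyclohex-1-ene-1-carboxylate | COC(=O)C1=C(N[C@H](C(C)C)C(=O)OC(C)(C)C)CCCC1 | intermediate
4 | methyl (1S)-2-{[(2R)-1-tert-butoxy-3-methyl-1-oxobutan-2-yl]imino}-1-methylcyclohexane-1-carboxylate | CC(C)[C@@H](N=C1CCCC[C@]1(C)C(=O)OC)C(=O)OC(C)(C)C | intermediate (not isolated)
5 | methyl (1S)-1-methyl-2-oxocyclohexane-1-carboxylate | O=C1CCCC[C@]1(C)C(=O)OC | intermediate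
6 | methyl (1S,3RS)-1,3-dimethyl-2-oxocyclohexane-1-carboxylate | O=C1C(C)CCC[C@]1(C)C(=O)OC | intermediate
7 | methyl (1S)-1,3-dimethyl-2-{[(trifluoromethyl)sulfonyl]oxy}cyclohex-2-ene-1-carboxylate | FC(F)(F)S(=O)(=O)OC1=C(C)CCC[C@]1(C)C(=O)OC | intermediate
8 | (6R)-6-(hydroxymethyl)-2,6-dimethylcyclohex-1-en-1-yl trifluoromethanesulfonate | FC(F)(F)S(=O)(=O)OC1=C(C)CCC[C@]1(C)CO | intermediate
9 | methyl geranate, methyl (2E)-3,7-dimethylocta-2,6-dienoate | COC(=O)/C=C(\C)CCC=C(C)C | starting material
10 | methyl (2E,6E)-3,7-dimethyl-8-oxoocta-2,6-dienoate | COC(=O)/C=C(\C)CC/C=C(\C)C=O | intermediate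
11 | methyl (2E,6E)-3,7-dimethylnona-2,6-dien-8-ynoate | COC(=O)/C=C(\C)CC/C=C(\C)C#C | intermediate
12 | methyl (2E,6E)-9-[(6S)-6-(hydroxymethyl)-2,6-dimethylcyclohex-1-en-1-yl]-3,7-dimethylnona-2,6-dien-8-ynoate | COC(=O)/C=C(\C)CC/C=C(\C)C#CC1=C(C)CCC[C@]1(C)CO | intermediate
13 | methyl (2E,6E)-8-[(1Z,3aS)-3a,7-dimethyl-3a,4,5,6-tetrahydro-2-benzofuran-1(3H)-ylidene]-3,7-dimethylocta-2,6-dienoate | COC(=O)/C=C(\C)CC/C=C(\C)/C=C1\OC[C@@]2(C)CCCC(C)=C12 | intermediate (not isolated)
14 | methyl (4S,9R,10S,13E)-6,18-epoxylabda-5,7,13-trien-15-oate | COC(=O)/C=C(\C)CC[C@@H]1C(C)=CC2=C3[C@@](C)(CO2)CCC[C@@]13C | intermediate (not isolated)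
15 | methyl (4S,5S,9R,10S,13E)-18-hydroxy-6-oxolabda-7,13-dien-15-oate | COC(=O)/C=C(\C)CC[C@@H]1C(C)=CC(=O)[C@@H]2[C@@](C)(CO)CCC[C@@]12C | intermediate
16 | methyl (4S,5S,6S,9R,10S,13E)-6,18-dihydroxylabda-7,13-dien-15-oate | COC(=O)/C=C(\C)CC[C@@H]1C(C)=C[C@H](O)[C@@H]2[C@@](C)(CO)CCC[C@@]12C | intermediate
17 | methyl (4S,5S,6S,9R,10S,13E)-6-hydroxy-18-oxolabda-7,13-dien-15-oate | COC(=O)/C=C(\C)CC[C@@H]1C(C)=C[C@H](O)[C@@H]2[C@@](C)(C=O)CCC[C@@]12C | intermediate
18 | methyl (4S,5S,6R,9R,10S,13E)-6,18-epoxy-18-hydroxylabda-7,13-dien-15-oate (lactol, both C18 epimers) | COC(=O)/C=C(\C)CC[C@@H]1C(C)=C[C@H]2OC(O)[C@@]3(C)CCC[C@]1(C)[C@H]23 | intermediate (not isolated)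
19 | methyl (4S,5S,6R,9R,10S,13E)-6,18-dihydroxylabda-7,13-dien-15-oate (CNP0149445.1) | COC(=O)/C=C(\C)CC[C@@H]1C(C)=C[C@@H](O)[C@@H]2[C@@](C)(CO)CCC[C@@]12C | target

**Step count and risks**
Total: 12 steps. Longest linear sequence: 10 steps (steps 1–5 and 8–12); the side-chain branch is steps 6–7.

Steps most likely to fail:

Step 9. The hydroxyl may add in the 6-endo sense to C7, which leaves no electrophile at C10. Enol ether 13 may be protonated at C9 instead of C7, giving a cross-conjugated pentadienyl cation that closes to a five-membered ring. Reversible proton loss next to the cationic centres may scramble C9. The facial bias at C10 may be too small. The fallback sets out from 12 and comes back at 19, closing ring B by a pericyclic reaction instead. Semihydrogenation of the alkyne (H2, lead-poisoned Pd/CaCO3, quinoline, EtOAc/hexane) gives the (8Z)-triene methyl (2E,6E,8Z)-9-[(6S)-6-(hydroxymethyl)-2,6-dimethylcyclohex-1-en-1-yl]-3,7-dimethylnona-2,6,8-trienoate F1. Irradiation (λ ≥ 300 nm, Et2O, 0 °C) brings about the conrotatory 6π-electrocyclisation known from the previtamin D → provitamin D ring closure, which places H9 and the C10 methyl anti and gives the ring-B diene methyl (4S,9R,10S,13E)-18-hydroxylabda-5,7,13-trien-15-oate F2. The helical sense of this closure is not controlled by a tether, so chromatographic purification and recycling of unchanged triene should be expected. Hydroboration–oxidation (BH3·THF, 0 °C; NaBO3) then adds boron to C6 and hydrogen to C5 on the face opposite the C10 methyl, as in the conversion of steroidal 5,7-dienes into 6α-hydroxy-Δ7 compounds, and should give 19 directly.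

Step 12. E1 loss of H5, H9 or a C17 proton from the allyl cation may compete with capture by the aldehyde oxygen, which would form dienes and scramble C9. The fallback sets out from 16 and comes back at 19, putting the C6 oxygen in by hydroboration instead of substitution. Silylation of the primary alcohol (TBSCl, imidazole, DMF) gives methyl (4S,5S,6S,9R,10S,13E)-18-(tert-butyldimethylsilyloxy)-6-hydroxylabda-7,13-dien-15-oate F3. Anti-elimination of the axial C6 hydroxyl with the trans-diaxial H5 (POCl3, pyridine, 0 °C → rt) gives the diene methyl (4S,9R,10S,13E)-18-(tert-butyldimethylsilyloxy)labda-5,7,13-trien-15-oate F4. Hydroboration–oxidation (BH3·THF; NaBO3) gives methyl (4S,5S,6R,9R,10S,13E)-18-(tert-butyldimethylsilyloxy)-6-hydroxylabda-7,13-dien-15-oate F5, and TBAF in THF should then give 19.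

Step 11. The primary alcohol is neopentylic and slow, so the oxoammonium salt may also oxidise the secondary allylic alcohol, or over-oxidation may occur. The fallback sets out from 16 and comes back at 19 without any change of oxidation level at C18. Selective acylation of the primary alcohol (4-nitrobenzoyl chloride, pyridine, CH2Cl2, 0 °C) gives methyl (4S,5S,6S,9R,10S,13E)-6-hydroxy-18-(4-nitrobenzoyloxy)labda-7,13-dien-15-oate F6. Mitsunobu inversion of the C6 alcohol (4-nitrobenzoic acid, PPh3, DIAD, toluene) gives methyl (4S,5S,6R,9R,10S,13E)-6,18-bis(4-nitrobenzoyloxy)labda-7,13-dien-15-oate F7. Methanolysis (K2CO3, MeOH) should then give 19.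

**Further compounds**
F1 | step 9 | methyl (2E,6E,8Z)-9-[(6S)-6-(hydroxymethyl)-2,6-dimethylcyclohex-1-en-1-yl]-3,7-dimethylnona-2,6,8-trienoate | COC(=O)/C=C(\C)CC/C=C(\C)/C=C\C1=C(C)CCC[C@]1(C)CO
F2 | step 9 | methyl (4S,9R,10S,13E)-18-hydroxylabda-5,7,13-trien-15-oate | COC(=O)/C=C(\C)CC[C@@H]1C(C)=CC=C2[C@@](C)(CO)CCC[C@@]12C
F3 | step 12 | methyl (4S,5S,6S,9R,10S,13E)-18-(tert-butyldimethylsilyloxy)-6-hydroxylabda-7,13-dien-15-oate | COC(=O)/C=C(\C)CC[C@@H]1C(C)=C[C@H](O)[C@@H]2[C@@](C)(CO[Si](C)(C)C(C)(C)C)CCC[C@@]12C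
F4 | step 12 | methyl (4S,9R,10S,13E)-18-(tert-butyldimethylsilyloxy)labda-5,7,13-trien-15-oate | COC(=O)/C=C(\C)CC[C@@H]1C(C)=CC=C2[C@@](C)(CO[Si](C)(C)C(C)(C)C)CCC[C@@]12C
F5 | step 12 | methyl (4S,5S,6R,9R,10S,13E)-18-(tert-butyldimethylsilyloxy)-6-hydroxylabda-7,13-dien-15-oate | COC(=O)/C=C(\C)CC[C@@H]1C(C)=C[C@@H](O)[C@@H]2[C@@](C)(CO[Si](C)(C)C(C)(C)C)CCC[C@@]12C
F6 | step 11 | methyl (4S,5S,6S,9R,10S,13E)-6-hydroxy-18-(4-nitrobenzoyloxy)labda-7,13-dien-15-oate | COC(=O)/C=C(\C)CC[C@@H]1C(C)=C[C@H](O)[C@@H]2[C@@](C)(COC(=O)c3ccc(cc3)[N+](=O)[O-])CCC[C@@]12C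
F7 | step 11 | methyl (4S,5S,6R,9R,10S,13E)-6,18-bis(4-nitrobenzoyloxy)labda-7,13-dien-15-oate | COC(=O)/C=C(\C)CC[C@@H]1C(C)=C[C@@H](OC(=O)c3ccc(cc3)[N+](=O)[O-])[C@@H]2[C@@](C)(COC(=O)c3ccc(cc3)[N+](=O)[O-])CCC[C@@]12C
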